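(The constants were set for the occasion, and the outcome is calculated.)

I had 1.5 min of stirring, and the first question was whether that was long against the life of the reagent.

substrate 0.50 mM; partner 1.50 equiv; reagent 1.05 equiv; time 1.5 min

    reagent + partner → second intermediate (k1 = 170 M⁻¹ s⁻¹)
    substrate + reagent → open intermediate (k2 = 1400 M⁻¹ s⁻¹)
    target → over-reaction product (k3 = 5.0 × 10⁻⁴ s⁻¹)
    open intermediate + second intermediate → target (k4 = 1700 M⁻¹ s⁻¹)

* how much of the substrate has reacted by 1.5 min
* how much target there is at 1.5 min, in percent of the substrate charged
* how much open intermediate there is at 1.5 min, in percent of the substrate charged
* amount of target if the flask were left three thousand times as long, in percent of the substrate charged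

It was: substrate and partner together halve the reagent at the start in 0.838 s, far shorter than the run, so I asked how its 1.05 equiv divides between them. The division follows the selectivity factor, the substrate's rate constant over the partner's, 8.24, multiplied by the ratio of substrate to partner present.

At the charged ratio, the substrate would take 88.8% of its charge. But both curves fall, so I replaced each by its mean, halfway to that first end point. The mean ratio of rates became 3.23, which gave the partner 0.248 of the substrate's charge in reagent and left the substrate 80.2% reacted. A further pass gave 82.1%, so I put the error of the mean at about 2 percentage points.

Did the second intermediate then couple? Its half-life against the open intermediate left over is 1.47 s, short against the run, so I let it convert one for one. That left 55.3% open intermediate. The target's half-life of 23.1 min is longer than the run, so I expected 23.8% target. After the long stay its decay exponent is 135, which leaves <0.001%.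

The forecast gave 79% conversion, 25% target, 53% open intermediate, less than mine, and 0% target after the long stay, saying "The reagent is gone within seconds".

The simulation gave 79.1%, 24.9%, 53.1% and 0%.

At 0.0157 min the substrate's step was using reagent 3.5 times as fast as the partner's, and at 1.50 min, with reagent at 0%, this flask held 21% of its substrate and 83% of its partner, whose logarithms stand in the ratio 8.24 against the selectivity factor of 8.24. With 3.80 equiv of partner, the same two steps on 8.24 gave 71.8% and then 62.2%, and that neighbouring flask stood at 62.4% conversion.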